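## Structural features

The target is a C37 norcarotenoid-type butenolide in which three rings hang on one conjugated polyenyne. Ring A, an (R)-4-hydroxy-2,6,6-trimethylcyclohex-1-ene, is bonded through its tetrasubstituted sp2 carbon to a C≡C unit; the alkyne continues as an all-E tetraene with methyl branches on its first and last sp2 carbons and ends as the (Z)-alkylidene group at C5 of a furan-2(5H)-one, whose C3 carries an (E)-ethenyl bridge to the quaternary oxirane carbon of ring B, a 4-hydroxy-2,2,6-trimethyl-7-oxabicyclo[4.1.0]heptane. Of the four stereocentres one stands alone (the ring A carbinol); the other three sit in ring B, where the two adjacent, fully substituted oxirane carbons are 1,3-related to the carbinol carbon and the oxirane oxygen lies anti to the hydroxyl. The two carbinol carbons have the same spatial arrangement; their descriptors differ (R in ring A, S in ring B) only because the oxirane changes the substituent priorities, so both rings can come from one chiral-pool ketone. Fragile are the vinyl oxirane (acid turns it into a furanoid ether; zerovalent palladium or a conjugated carbanion can open it), the (Z)-ylidenebutenolide (bases, nucleophiles, Z/E drift), the polyene (light, acid, oxygen) and any terminal 1,3-diyne on the way. The real difficulty is the geometrically pure assembly of the branched polyenyne and its union with the butenolide–oxirane half under conditions that all of these groups survive. The key step exploits the methyl-bearing E trisubstituted alkene bonded directly to the ring A alkyne: a CH3–C(=CH–)–C≡C array is what syn addition of methyl and metal across the terminal triple bond of a ring A buta-1,3-diyne gives, and the alkenyl metal so formed can forge the next sp2–sp2 bond of the chain.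

## Logic of the disconnections

31 is cut first at the single bond between butenolide C3 and the ethenyl carbon, giving 23 and 30. This is the most convergent cut, and it keeps the oxirane away from every acidic, basic and organoaluminium step of the polyene half. The forward step must join two sp2 carbons under neutral conditions with retention and in the presence of two free hydroxyls.

23 is traced through 22 to 18 and 19 by cutting the exocyclic C5=C bond of the butenolide. The lactone ring is then bought, with bromine at C3 as the handle for the last coupling. The forward step must react at the γ-carbon of the butenolide and give the Z alkylidene isomer.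

18 goes back through 17 to 16 by changing only the oxidation state of the terminal carbon. Carrying that carbon as an ester keeps it inert towards the organometallic step.

16 is cut at two bonds at once: the C–CH3 bond of the branch next to the alkyne and the sp2–sp2 bond between that trisubstituted alkene and the next CH=, giving 8, 13 and 12. The branch methyl becomes a reagent and the alkene geometry follows from a syn addition, so no separate olefination is needed. The forward step must place methyl on the internal carbon of the terminal alkyne only, leave the ring-bound alkyne untouched, and couple with retention.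

8 is traced through 7 to 3 and 4 by cutting the bond between the ring sp2 carbon and the first alkyne carbon. The four-carbon diyne arrives in one piece. The forward step must couple at a tetrasubstituted enol triflate, and the terminal diyne is set free only just before use.

12 is cut at its trisubstituted C2=C3 bond into 10 and 11, and 10 goes back to 9 by exchanging bromine for the enolate oxygen. Both steps must preserve or give E geometry.

30 goes back through 29 and 28 to 27: the C–Sn and C–H bonds across the terminal alkyne are removed, the silyl ether is restored, and the alkyne is cut to the aldehyde one carbon shorter. The forward hydrometalation must put tin on the terminal carbon with E geometry, and the homologation must not touch the adjacent quaternary oxirane carbon.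

27 is traced through 26 to 25 by removing the two C–O bonds of the oxirane. Both oxirane stereocentres are then set in one oxygen transfer whose face is fixed by a chiral catalyst and reinforced by the remote silyloxy group; the forward step must deliver oxygen anti to that group.

25 goes back through 24 to 3 by removing the carbinol carbon as carbon monoxide, so 3 serves both rings. The forward carbonylation must work at the same hindered triflate.

3 is traced through 2 to 1: the enol triflate comes from the ketone, whose single enolisable position fixes the alkene position, and the carbinol stereocentre is bought.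

## Other disconnections considered

Alternative 1: The cut is the ring A bond between the gem-dimethyl carbon and the alkynyl-bearing sp2 carbon. In the forward direction an acyclic acetoxy dienyne A2 with an isopropenyl end and a silyl-capped enyne end is treated with cold methanesulfonic acid: protonation gives a tertiary cation, the enyne alkene closes the six-membered ring, and proton loss gives the conjugated cyclohexenyl alkyne A1. In its favour, ring, tetrasubstituted alkene and ring–alkyne bond arrive in one step without enol triflate or palladium, and the plan does not depend on the chiral ketone 1. On the ring–alkyne junction it is the better plan, since no coupling at a hindered tetrasubstituted carbon is needed. Against it here: the stereocentre must be brought in through A2, which needs its own asymmetric synthesis; the acetoxy group sits two carbons from the cation and can participate or eliminate; proton loss can give alkene isomers; and A1 carries an ethynyl, not a butadiynyl group, so two more alkyne carbons must be added before the methylalumination can be used. In structure both plans reach the same ring A enyne motif. In mechanism a strong-acid cationic cyclisation is less tolerant than the palladium coupling of a preformed ring. In step economy the chosen plan reaches 8 in four steps from 1, while A2 alone should need at least as many.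

Alternative 2: The cut takes out the lactone carbonyl carbon, that is the C2–C3 and C2–O1 bonds of the butenolide. In the forward direction a (Z)-β-iodo enone A4 that already carries the ring B ethenyl group is carbonylated with a palladium catalyst, carbon monoxide and triethylamine; the acylpalladium is captured by the enol oxygen of the cis ketone to give the ylidenebutenolide A3. In its favour, the lactone is closed under mild conditions, the Z geometry follows from the cyclisation, and the geometry is settled on a small fragment where isomers can be separated; on that point it is better than the chosen plan, which forms the alkylidene bond on the full ring A polyene in step 10. It also needs no tin for the butenolide. Against it here: A4 is a stereodefined iodo dienone with a vinyl oxirane and needs several steps; enolisation must go to the correct side and give O- rather than C-acylation; the oxirane is exposed to zerovalent palladium; and A3 ends in a protected allylic alcohol, so the whole ring A polyenyne must still be attached by a later olefination. In structure the alternative builds the lactone ring, whereas the chosen plan buys it as 19. In mechanism both rely on a cyclisation or elimination that favours the Z isomer and are equal there. In step economy the chosen plan is shorter, because the butenolide costs one step from two available partners.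

Alternative 3: The cut removes both C–O bonds of the oxirane. In the forward direction the cyclohexenylmethanol A6 is epoxidised with Ti(OiPr)4, a dialkyl tartrate and tert-butyl hydroperoxide to give the anti epoxy alcohol A5. In its favour, both quaternary oxirane carbons are set in one reagent-controlled step. This transformation does not compete with the chosen key step: the chosen route adopts it as step 14 (A6 is compound 25, A5 is compound 26), so on the oxirane the two plans are equal. What speaks against making it the organising disconnection is that it forms no carbon–carbon bond and leaves the polyenyne and the butenolide unsolved. A plan centred on it would grow the chain linearly outward from A5 and carry the acid-sensitive oxirane through many more steps, where the chosen plan introduces ring B in the last step. In structure the alternative addresses two stereocentres and the chosen key step addresses a branched alkene and two skeletal bonds. In mechanism it is a directed oxygen transfer against a carbometalation and cross-coupling. In step economy it is neutral, since any plan needs it or an equivalent.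

Key step: step 7

Assumption: 1, 4, 9, 11, 13 and 19 are taken as purchasable, and 8 is handled only in solution because terminal 1,3-diynes decompose when concentrated.

## Steps

Step 1
Reactants: 1 (4R,6R)-actinol [(4R,6R)-4-hydroxy-2,2,6-trimethylcyclohexan-1-one]
Product: 2 (4R,6R)-4-(tert-butyldimethylsilyloxy)-2,2,6-trimethylcyclohexan-1-one
Conditions: TBSCl, imidazole, DMF, rt
Reagents that add atoms: tert-butyldimethylsilyl chloride, CC(C)(C)[Si](C)(C)Cl
Why: Silyl ether formation masks the only O–H before the enolate, organoaluminium and hydride steps; no stereocentre is touched.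

Step 2
Reactants: 2 (4R,6R)-4-(tert-butyldimethylsilyloxy)-2,2,6-trimethylcyclohexan-1-one
Product: 3 (R)-4-(tert-butyldimethylsilyloxy)-2,6,6-trimethylcyclohex-1-en-1-yl trifluoromethanesulfonate
Conditions: LiN(i-Pr)2, THF, −78 °C; PhNTf2, −78 °C to rt
Reagents that add atoms: N-phenylbis(trifluoromethanesulfonimide), O=S(=O)(N(c1ccccc1)S(=O)(=O)C(F)(F)F)C(F)(F)F
Why: Enolate O-triflation; the ketone has one α-hydrogen only (the other α-carbon is quaternary), so a single tetrasubstituted enol triflate should form. The methyl-bearing stereocentre is erased on purpose and the carbinol centre is remote.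

Step 3
Reactants: 3 (R)-4-(tert-butyldimethylsilyloxy)-2,6,6-trimethylcyclohex-1-en-1-yl trifluoromethanesulfonate; 4 1,4-bis(trimethylsilyl)buta-1,3-diyne
Product: 7 tert-butyldimethyl{[(R)-3,5,5-trimethyl-4-[4-(trimethylsilyl)buta-1,3-diyn-1-yl]cyclohex-3-en-1-yl]oxy}silane, via lithium 4-(trimethylsilyl)butadiynide 5 (not isolated), via 4-(trimethylsilyl)butadiynylzinc chloride 6 (not isolated)
Conditions: 4, MeLi·LiBr (1 equiv), Et2O/THF, rt; ZnCl2, 0 °C; 3, Pd(PPh3)4 (cat.), THF, rt to 45 °C
Reagents that add atoms: none
Why: Methyllithium removes one silyl group of 4 as tetramethylsilane to give acetylide 5; transmetalation to zinc and Negishi alkynylation of the enol triflate form the ring sp2–sp bond. No copper is present, so oxidative diyne dimerisation is avoided, and the volatile monosilyl diyne is never isolated.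

Step 4
Reactants: 7 tert-butyldimethyl{[(R)-3,5,5-trimethyl-4-[4-(trimethylsilyl)buta-1,3-diyn-1-yl]cyclohex-3-en-1-yl]oxy}silane
Product: 8 {[(R)-4-(buta-1,3-diyn-1-yl)-3,5,5-trimethylcyclohex-3-en-1-yl]oxy}(tert-butyl)dimethylsilane
Conditions: K2CO3 (cat.), MeOH/THF, 0 °C; extracted and used at once as a solution
Reagents that add atoms: none
Why: Methoxide-induced protodesilylation of the alkynylsilane; the hindered O-silyl ether should stay, and the terminal diyne is carried on without concentration.

Step 5
Reactants: 9 glutaconaldehyde potassium salt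
Product: 10 (2E,4E)-5-bromopenta-2,4-dienal
Conditions: PPh3, Br2, CH2Cl2, 0 °C to rt, dark
Reagents that add atoms: bromine, BrBr
Why: Ph3PBr2 made in the flask turns the enolate oxygen into an oxyphosphonium leaving group and bromide replaces it by vinylogous addition–elimination (deoxybromination of a vinylogous carboxylate); the conjugated dienal should settle in the E,E form.

Step 6
Reactants: 10 (2E,4E)-5-bromopenta-2,4-dienal; 11 ethyl 2-(triphenylphosphoranylidene)propanoate
Product: 12 ethyl (2E,4E,6E)-7-bromo-2-methylhepta-2,4,6-trienoate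
Conditions: CH2Cl2, rt, dark
Reagents that add atoms: none
Why: Wittig olefination with a stabilised α-branched ylide is E-selective and leaves the alkenyl bromide alone.

Step 7
Reactants: 8 {[(R)-4-(buta-1,3-diyn-1-yl)-3,5,5-trimethylcyclohex-3-en-1-yl]oxy}(tert-butyl)dimethylsilane; 13 trimethylaluminium; 12 ethyl (2E,4E,6E)-7-bromo-2-methylhepta-2,4,6-trienoate
Product: 16 ethyl (2E,4E,6E,8E)-11-[(R)-4-(tert-butyldimethylsilyloxy)-2,6,6-trimethylcyclohex-1-en-1-yl]-2,9-dimethylundeca-2,4,6,8-tetraen-10-ynoate, via (E)-alkenyldimethylalane 14 (not isolated), via (E)-alkenylzinc chloride 15 (not isolated)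
Conditions: 13 (3 equiv), Cp2ZrCl2 (cat.), CH2Cl2, 0 °C to rt; volatiles removed in vacuo; THF, ZnCl2, 12, Pd(PPh3)4 (cat.), rt, dark
Reagents that add atoms: none
Why: Cp2ZrCl2 and 13 form a methylzirconocene–aluminium species that adds CH3 and metal syn across the terminal C≡C of 8; methyl goes to the internal carbon because the metal takes the unhindered terminal one, and zirconium-to-aluminium exchange gives the E-alkenylalane 14 and returns the catalyst. The ring-bound triple bond is disubstituted and shielded by the gem-dimethyl group and the ring methyl, so it should not compete, and the silyl ether is inert to the alane. Excess 13 is pumped off because it would otherwise transfer methyl to palladium; ZnCl2 then converts 14 into the alkenylzinc 15. Zerovalent palladium inserts into the C–Br bond of 12 with retention, 15 transmetalates, and reductive elimination forms the C7–C8 bond of 16 with retention, so the new trisubstituted alkene and the alkenes of 12 should all stay E. The closest known reaction type is the zirconium-catalysed methylalumination of terminal alkynes, conjugated enynes and diynes included, followed by palladium/zinc cross-coupling with alkenyl halides (Negishi). No ring is closed and no stereocentre is formed; two skeletal bonds are made, C9–CH3 and C7–C8. The step needs regioselective syn addition (secured by the terminal alkyne and the four-centre addition), discrimination between the two triple bonds (secured by sterics) and ester tolerance (secured by the mild alkenylzinc at room temperature).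

Step 8
Reactants: 16 ethyl (2E,4E,6E,8E)-11-[(R)-4-(tert-butyldimethylsilyloxy)-2,6,6-trimethylcyclohex-1-en-1-yl]-2,9-dimethylundeca-2,4,6,8-tetraen-10-ynoate
Product: 17 (2E,4E,6E,8E)-11-[(R)-4-(tert-butyldimethylsilyloxy)-2,6,6-trimethylcyclohex-1-en-1-yl]-2,9-dimethylundeca-2,4,6,8-tetraen-10-yn-1-ol
Conditions: i-Bu2AlH, CH2Cl2, −78 °C; aq. potassium sodium tartrate
Reagents that add atoms: none
Why: 1,2-Reduction of the conjugated ester by the aluminium hydride gives the allylic alcohol; alkyne, polyene and silyl ether are not reduced at this temperature.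

Step 9
Reactants: 17 (2E,4E,6E,8E)-11-[(R)-4-(tert-butyldimethylsilyloxy)-2,6,6-trimethylcyclohex-1-en-1-yl]-2,9-dimethylundeca-2,4,6,8-tetraen-10-yn-1-ol
Product: 18 (2E,4E,6E,8E)-11-[(R)-4-(tert-butyldimethylsilyloxy)-2,6,6-trimethylcyclohex-1-en-1-yl]-2,9-dimethylundeca-2,4,6,8-tetraen-10-ynal
Conditions: MnO2, CH2Cl2, rt, dark
Reagents that add atoms: none
Why: Selective oxidation of an allylic alcohol to the conjugated aldehyde on the MnO2 surface, neutral and without over-oxidation.

Step 10
Reactants: 18 (2E,4E,6E,8E)-11-[(R)-4-(tert-butyldimethylsilyloxy)-2,6,6-trimethylcyclohex-1-en-1-yl]-2,9-dimethylundeca-2,4,6,8-tetraen-10-ynal; 19 3-bromofuran-2(5H)-one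
Product: 22 (Z)-3-bromo-5-[(2E,4E,6E,8E)-11-[(R)-4-(tert-butyldimethylsilyloxy)-2,6,6-trimethylcyclohex-1-en-1-yl]-2,9-dimethylundeca-2,4,6,8-tetraen-10-yn-1-ylidene]furan-2(5H)-one, via 3-bromo-2-silyloxyfuran 20 (not isolated), via silyl aldol adduct 21 (not isolated)
Conditions: TBSOTf, i-Pr2NEt, CH2Cl2, −78 to 0 °C; then DBU, 0 °C to rt, dark
Reagents that add atoms: none
Why: One-flask vinylogous Mukaiyama aldol addition and elimination: 19 is O-silylated to furan 20, which adds through its free α-carbon (C5) to the silyl-activated aldehyde to give 21; DBU then removes the acidic C5 proton and expels silanolate (E1cB). The Z alkylidene isomer, in which the chain avoids the ring C4–H, should dominate.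

Step 11
Reactants: 22 (Z)-3-bromo-5-[(2E,4E,6E,8E)-11-[(R)-4-(tert-butyldimethylsilyloxy)-2,6,6-trimethylcyclohex-1-en-1-yl]-2,9-dimethylundeca-2,4,6,8-tetraen-10-yn-1-ylidene]furan-2(5H)-one
Product: 23 (Z)-3-bromo-5-[(2E,4E,6E,8E)-11-[(R)-4-hydroxy-2,6,6-trimethylcyclohex-1-en-1-yl]-2,9-dimethylundeca-2,4,6,8-tetraen-10-yn-1-ylidene]furan-2(5H)-one
Conditions: HF·pyridine, pyridine, THF, 0 °C to rt, dark
Reagents that add atoms: none
Why: Fluoride cleavage of the secondary silyl ether under buffered, weakly acidic conditions; this half has no oxirane, and the base-sensitive enol lactone is spared.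

Step 12
Reactants: 3 (R)-4-(tert-butyldimethylsilyloxy)-2,6,6-trimethylcyclohex-1-en-1-yl trifluoromethanesulfonate
Product: 24 methyl (R)-4-(tert-butyldimethylsilyloxy)-2,6,6-trimethylcyclohex-1-ene-1-carboxylate
Conditions: Pd(OAc)2 (cat.), PPh3, CO (1 atm), MeOH, Et3N, DMF, 60 °C
Reagents that add atoms: carbon monoxide, [C-]#[O+]; methanol, CO
Why: Palladium-catalysed methoxycarbonylation of an enol triflate (oxidative addition, CO insertion, methanolysis of the acylpalladium) adds the carbon that becomes the ethenyl bridge.

Step 13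
Reactants: 24 methyl (R)-4-(tert-butyldimethylsilyloxy)-2,6,6-trimethylcyclohex-1-ene-1-carboxylate
Product: 25 [(R)-4-(tert-butyldimethylsilyloxy)-2,6,6-trimethylcyclohex-1-en-1-yl]methanol
Conditions: i-Bu2AlH, CH2Cl2, −78 to 0 °C; aq. potassium sodium tartrate
Reagents that add atoms: none
Why: Aluminium hydride reduction of the hindered conjugated ester to the allylic alcohol needed to direct the epoxidation.

Step 14
Reactants: 25 [(R)-4-(tert-butyldimethylsilyloxy)-2,6,6-trimethylcyclohex-1-en-1-yl]methanol
Product: 26 [(1R,4S,6R)-4-(tert-butyldimethylsilyloxy)-2,2,6-trimethyl-7-oxabicyclo[4.1.0]heptan-1-yl]methanol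
Conditions: Ti(OiPr)4, D-(−)-diethyl tartrate, t-BuOOH, 4 Å MS, CH2Cl2, −20 °C
Reagents that add atoms: tert-butyl hydroperoxide, CC(C)(C)OO
Why: Katsuki–Sharpless asymmetric epoxidation: the allylic alkoxide binds the titanium tartrate and the peroxide oxygen is delivered within the complex. With the D-(−)-tartrate the face attacked is the one anti to the ring silyloxy group, which should also be the sterically easier face, so reagent and substrate control reinforce each other and both oxirane carbons are set together.

Step 15
Reactants: 26 [(1R,4S,6R)-4-(tert-butyldimethylsilyloxy)-2,2,6-trimethyl-7-oxabicyclo[4.1.0]heptan-1-yl]methanol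
Product: 27 (1S,4S,6R)-4-(tert-butyldimethylsilyloxy)-2,2,6-trimethyl-7-oxabicyclo[4.1.0]heptane-1-carbaldehyde
Conditions: (n-Pr4N)RuO4 (cat.), N-methylmorpholine N-oxide, 4 Å MS, CH2Cl2, rt
Reagents that add atoms: none
Why: Ley–Griffith oxidation under neutral conditions; the aldehyde has no α-hydrogen, so the adjacent stereocentre cannot epimerise (its descriptor changes by priority only).

Step 16
Reactants: 27 (1S,4S,6R)-4-(tert-butyldimethylsilyloxy)-2,2,6-trimethyl-7-oxabicyclo[4.1.0]heptane-1-carbaldehyde
Product: 28 (1R,4S,6R)-4-(tert-butyldimethylsilyloxy)-1-ethynyl-2,2,6-trimethyl-7-oxabicyclo[4.1.0]heptane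
Conditions: dimethyl (1-diazo-2-oxopropyl)phosphonate, K2CO3, MeOH, 0 °C to rt
Reagents that add atoms: dimethyl (1-diazo-2-oxopropyl)phosphonate, COP(=O)(OC)C(=[N+]=[N-])C(C)=O
Why: Seyferth–Gilbert homologation in the Ohira–Bestmann form: methanolysis of the reagent gives the diazomethylphosphonate anion, which adds to the aldehyde; loss of phosphate and nitrogen and a 1,2-shift give the terminal alkyne. The hindered tetrasubstituted oxirane should resist methoxide.

Step 17
Reactants: 28 (1R,4S,6R)-4-(tert-butyldimethylsilyloxy)-1-ethynyl-2,2,6-trimethyl-7-oxabicyclo[4.1.0]heptane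
Product: 29 (1R,3S,6R)-6-ethynyl-1,5,5-trimethyl-7-oxabicyclo[4.1.0]heptan-3-ol
Conditions: n-Bu4NF, THF, 0 °C to rt
Reagents that add atoms: none
Why: Fluoride desilylation under basic conditions, which this half tolerates because it has no lactone, and which avoid the acid that would rearrange the oxirane.

Step 18
Reactants: 29 (1R,3S,6R)-6-ethynyl-1,5,5-trimethyl-7-oxabicyclo[4.1.0]heptan-3-ol
Product: 30 (1R,3S,6S)-1,5,5-trimethyl-6-[(E)-2-(tributylstannyl)ethenyl]-7-oxabicyclo[4.1.0]heptan-3-ol
Conditions: Bu3SnH (slow addition), PdCl2(PPh3)2 (cat.), THF, 0 °C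
Reagents that add atoms: tributyltin hydride, CCCC[SnH](CCCC)CCCC
Why: Palladium-catalysed hydrostannation, a syn addition of Sn–H across the terminal alkyne; the fully substituted propargylic carbon steers tin to the terminal carbon and gives the E stannane. Fast Sn–H oxidative addition is expected to outrun attack of palladium on the propargylic oxirane.

Step 19
Reactants: 23 (Z)-3-bromo-5-[(2E,4E,6E,8E)-11-[(R)-4-hydroxy-2,6,6-trimethylcyclohex-1-en-1-yl]-2,9-dimethylundeca-2,4,6,8-tetraen-10-yn-1-ylidene]furan-2(5H)-one; 30 (1R,3S,6S)-1,5,5-trimethyl-6-[(E)-2-(tributylstannyl)ethenyl]-7-oxabicyclo[4.1.0]heptan-3-ol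
Product: 31 (Z)-3-[(E)-2-[(1S,4S,6R)-4-hydroxy-2,2,6-trimethyl-7-oxabicyclo[4.1.0]heptan-1-yl]ethenyl]-5-[(2E,4E,6E,8E)-11-[(R)-4-hydroxy-2,6,6-trimethylcyclohex-1-en-1-yl]-2,9-dimethylundeca-2,4,6,8-tetraen-10-yn-1-ylidene]furan-2(5H)-one
Conditions: Pd2(dba)3 (cat.), AsPh3, DMF, rt, dark
Reagents that add atoms: none
Why: Stille coupling: zerovalent palladium adds to the electron-poor C3–Br bond of the butenolide, the E-alkenyl group moves from tin to palladium and reductive elimination follows, all with retention. The medium is neutral, so free hydroxyls, oxirane and enol lactone should survive, and no stereocentre is involved.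

## Compound list

1 | (4R,6R)-actinol, (4R,6R)-4-hydroxy-2,2,6-trimethylcyclohexan-1-one | C[C@H]1C(=O)C(C)(C)C[C@H](O)C1 | starting material
2 | (4R,6R)-4-(tert-butyldimethylsilyloxy)-2,2,6-trimethylcyclohexan-1-one | C[C@H]1C(=O)C(C)(C)C[C@H](O[Si](C)(C)C(C)(C)C)C1 | intermediate
3 | (R)-4-(tert-butyldimethylsilyloxy)-2,6,6-trimethylcyclohex-1-en-1-yl trifluoromethanesulfonate | CC1=C(OS(=O)(=O)C(F)(F)F)C(C)(C)C[C@H](O[Si](C)(C)C(C)(C)C)C1 | intermediate
4 | 1,4-bis(trimethylsilyl)buta-1,3-diyne | C[Si](C)(C)C#CC#C[Si](C)(C)C | starting material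
5 | lithium 4-(trimethylsilyl)buta-1,3-diyn-1-ide (not isolated) | [Li]C#CC#C[Si](C)(C)C | intermediate
6 | chloro[4-(trimethylsilyl)buta-1,3-diyn-1-yl]zinc (not isolated) | Cl[Zn]C#CC#C[Si](C)(C)C | intermediate
7 | tert-butyldimethyl{[(R)-3,5,5-trimethyl-4-[4-(trimethylsilyl)buta-1,3-diyn-1-yl]cyclohex-3-en-1-yl]oxy}silane | CC1=C(C#CC#C[Si](C)(C)C)C(C)(C)C[C@H](O[Si](C)(C)C(C)(C)C)C1 | intermediate
8 | {[(R)-4-(buta-1,3-diyn-1-yl)-3,5,5-trimethylcyclohex-3-en-1-yl]oxy}(tert-butyl)dimethylsilane | CC1=C(C#CC#C)C(C)(C)C[C@H](O[Si](C)(C)C(C)(C)C)C1 | intermediate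
9 | glutaconaldehyde potassium salt, potassium (1E,3E)-5-oxopenta-1,3-dien-1-olate | [K+].[O-]/C=C/C=C/C=O | starting material
10 | (2E,4E)-5-bromopenta-2,4-dienal | O=C/C=C/C=C/Br | intermediate
11 | ethyl 2-(triphenylphosphoranylidene)propanoate | CCOC(=O)C(C)=P(c1ccccc1)(c1ccccc1)c1ccccc1 | starting material
12 | ethyl (2E,4E,6E)-7-bromo-2-methylhepta-2,4,6-trienoate | CCOC(=O)/C(C)=C/C=C/C=C/Br | intermediate
13 | trimethylaluminium | C[Al](C)C | starting material
14 | dimethyl{(E)-4-[(R)-4-(tert-butyldimethylsilyloxy)-2,6,6-trimethylcyclohex-1-en-1-yl]-2-methylbut-1-en-3-yn-1-yl}alane (not isolated) | CC1=C(C#C/C(C)=C/[Al](C)C)C(C)(C)C[C@H](O[Si](C)(C)C(C)(C)C)C1 | intermediate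
15 | chloro{(E)-4-[(R)-4-(tert-butyldimethylsilyloxy)-2,6,6-trimethylcyclohex-1-en-1-yl]-2-methylbut-1-en-3-yn-1-yl}zinc (not isolated) | CC1=C(C#C/C(C)=C/[Zn]Cl)C(C)(C)C[C@H](O[Si](C)(C)C(C)(C)C)C1 | intermediate
16 | ethyl (2E,4E,6E,8E)-11-[(R)-4-(tert-butyldimethylsilyloxy)-2,6,6-trimethylcyclohex-1-en-1-yl]-2,9-dimethylundeca-2,4,6,8-tetraen-10-ynoate | CC1=C(C#C/C(C)=C/C=C/C=C/C=C(C)/C(=O)OCC)C(C)(C)C[C@H](O[Si](C)(C)C(C)(C)C)C1 | intermediate
17 | (2E,4E,6E,8E)-11-[(R)-4-(tert-butyldimethylsilyloxy)-2,6,6-trimethylcyclohex-1-en-1-yl]-2,9-dimethylundeca-2,4,6,8-tetraen-10-yn-1-ol | CC1=C(C#C/C(C)=C/C=C/C=C/C=C(C)/CO)C(C)(C)C[C@H](O[Si](C)(C)C(C)(C)C)C1 | intermediate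
18 | (2E,4E,6E,8E)-11-[(R)-4-(tert-butyldimethylsilyloxy)-2,6,6-trimethylcyclohex-1-en-1-yl]-2,9-dimethylundeca-2,4,6,8-tetraen-10-ynal | CC1=C(C#C/C(C)=C/C=C/C=C/C=C(C)/C=O)C(C)(C)C[C@H](O[Si](C)(C)C(C)(C)C)C1 | intermediate
19 | 3-bromofuran-2(5H)-one | O=C1OCC=C1Br | starting material
20 | [(3-bromofuran-2-yl)oxy](tert-butyl)dimethylsilane (not isolated) | CC(C)(C)[Si](C)(C)Oc1occc1Br | intermediate
21 | 3-bromo-5-[(2E,4E,6E,8E)-1-(tert-butyldimethylsilyloxy)-11-[(R)-4-(tert-butyldimethylsilyloxy)-2,6,6-trimethylcyclohex-1-en-1-yl]-2,9-dimethylundeca-2,4,6,8-tetraen-10-yn-1-yl]furan-2(5H)-one, mixture of isomers at the two new centres (not isolated) | CC1=C(C#C/C(C)=C/C=C/C=C/C=C(C)/C(O[Si](C)(C)C(C)(C)C)C2C=C(Br)C(=O)O2)C(C)(C)C[C@H](O[Si](C)(C)C(C)(C)C)C1 | intermediate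
22 | (Z)-3-bromo-5-[(2E,4E,6E,8E)-11-[(R)-4-(tert-butyldimethylsilyloxy)-2,6,6-trimethylcyclohex-1-en-1-yl]-2,9-dimethylundeca-2,4,6,8-tetraen-10-yn-1-ylidene]furan-2(5H)-one | CC1=C(C#C/C(C)=C/C=C/C=C/C=C(C)/C=C2C=C(Br)C(=O)O/2)C(C)(C)C[C@H](O[Si](C)(C)C(C)(C)C)C1 | intermediate
23 | (Z)-3-bromo-5-[(2E,4E,6E,8E)-11-[(R)-4-hydroxy-2,6,6-trimethylcyclohex-1-en-1-yl]-2,9-dimethylundeca-2,4,6,8-tetraen-10-yn-1-ylidene]furan-2(5H)-one | CC1=C(C#C/C(C)=C/C=C/C=C/C=C(C)/C=C2C=C(Br)C(=O)O/2)C(C)(C)C[C@H](O)C1 | intermediate
24 | methyl (R)-4-(tert-butyldimethylsilyloxy)-2,6,6-trimethylcyclohex-1-ene-1-carboxylate | CC1=C(C(=O)OC)C(C)(C)C[C@H](O[Si](C)(C)C(C)(C)C)C1 | intermediate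
25 | [(R)-4-(tert-butyldimethylsilyloxy)-2,6,6-trimethylcyclohex-1-en-1-yl]methanol | CC1=C(CO)C(C)(C)C[C@H](O[Si](C)(C)C(C)(C)C)C1 | intermediate
26 | [(1R,4S,6R)-4-(tert-butyldimethylsilyloxy)-2,2,6-trimethyl-7-oxabicyclo[4.1.0]heptan-1-yl]methanol | OC[C@@]12O[C@]1(C)C[C@@H](O[Si](C)(C)C(C)(C)C)CC2(C)C | intermediate
27 | (1S,4S,6R)-4-(tert-butyldimethylsilyloxy)-2,2,6-trimethyl-7-oxabicyclo[4.1.0]heptane-1-carbaldehyde | O=C[C@@]12O[C@]1(C)C[C@@H](O[Si](C)(C)C(C)(C)C)CC2(C)C | intermediate
28 | (1R,4S,6R)-4-(tert-butyldimethylsilyloxy)-1-ethynyl-2,2,6-trimethyl-7-oxabicyclo[4.1.0]heptane | C#C[C@@]12O[C@]1(C)C[C@@H](O[Si](C)(C)C(C)(C)C)CC2(C)C | intermediate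
29 | (1R,3S,6R)-6-ethynyl-1,5,5-trimethyl-7-oxabicyclo[4.1.0]heptan-3-ol | C#C[C@@]12O[C@]1(C)C[C@@H](O)CC2(C)C | intermediate
30 | (1R,3S,6S)-1,5,5-trimethyl-6-[(E)-2-(tributylstannyl)ethenyl]-7-oxabicyclo[4.1.0]heptan-3-ol | CCCC[Sn](CCCC)(CCCC)/C=C/[C@@]12O[C@]1(C)C[C@@H](O)CC2(C)C | intermediate
31 | (Z)-3-[(E)-2-[(1S,4S,6R)-4-hydroxy-2,2,6-trimethyl-7-oxabicyclo[4.1.0]heptan-1-yl]ethenyl]-5-[(2E,4E,6E,8E)-11-[(R)-4-hydroxy-2,6,6-trimethylcyclohex-1-en-1-yl]-2,9-dimethylundeca-2,4,6,8-tetraen-10-yn-1-ylidene]furan-2(5H)-one | CC1=C(C#C/C(C)=C/C=C/C=C/C=C(C)/C=C2C=C(/C=C/[C@@]34O[C@]3(C)C[C@@H](O)CC4(C)C)C(=O)O/2)C(C)(C)C[C@H](O)C1 | target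

## Step count and least certain steps

Total step count: 19. Longest linear sequence: 10 steps (1, 2, 3, 4, 7, 8, 9, 10, 11, 19; the ring B branch 1, 2, 12 to 18, 19 is equally long).

Step 7 (key step). The most likely failure is deprotonation of the acidic terminal C–H of the conjugated diyne by the methylalane, which gives an alkynylalane instead of carbometalation. Slow over-addition to the ring-bound alkyne, or methyl transfer to palladium from alane not fully removed, may follow. The fallback builds the same ester without any carbometalation, from the alkyne outwards. It sets out from 3: Sonogashira coupling (PdCl2(PPh3)2, CuI, Et3N) with purchasable (E)-3-methylpent-2-en-4-yn-1-ol, which already holds the branch methyl and the E alkene, should give the ring A enynol F1. MnO2 oxidation gives the enynal F2; two successive two-carbon Wittig homologations with (triphenylphosphoranylidene)acetaldehyde give the dienynal F3 and the trienynal F4; a last Wittig reaction with 11 comes back to the route at 16.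

Step 10. The elimination may lose Z/E control, the silyloxyfuran may add at a remote position of the activated polyenal, or the silyl triflate may oligomerise the polyene. The fallback forms the lactone by cyclisation onto an alkyne. It sets out from 18: Seyferth–Gilbert homologation gives the terminal alkyne F5; Sonogashira coupling at the β-bromide of ethyl (E)-2,3-dibromopropenoate (the bromide cis to the ester) gives the bromo enynoate F6; LiOH gives the bromo enynoic acid F7; AgNO3-catalysed 5-exo-dig lactonisation, an anti addition of carboxylate and metal across the alkyne that dictates the Z geometry, comes back to the route at 22.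

Step 18. Zerovalent palladium may ionise the propargylic oxirane by SN2' attack before hydrostannation, and some tin may end on the internal carbon. The fallback never exposes an alkynyl oxirane to palladium. It sets out from 27: chromium-mediated stannyl olefination of the aldehyde (CrCl2, Bu3SnCHBr2, LiI, a Takai-type reaction) should give the E silyl stannane F8 directly, and n-Bu4NF then removes the silyl group to come back to the route at 30.

Step 19. With the complete polyene present, palladium may open the vinyl oxirane, the alkylidene or chain alkenes may isomerise under palladium and light, and the stannane may homocouple. The fallback moves the palladium step to a small fragment and closes the synthesis by a condensation. It sets out from 28, 19 and 18: hydrostannation of 28 gives the silyl stannane F8; Stille coupling of F8 with 19 gives the ring B dienyl butenolide F9; its lithium dienolate (LiN(SiMe3)2, THF, −78 °C) adds through the γ-carbon to 18 to give the aldol F10; mesylation and E1cB elimination (MsCl, Et3N) give the bis-silyl ether F11; n-Bu4NF buffered with AcOH comes back to the route at 31.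

## Further compounds

F1 | step 7 | (E)-5-[(R)-4-(tert-butyldimethylsilyloxy)-2,6,6-trimethylcyclohex-1-en-1-yl]-3-methylpent-2-en-4-yn-1-ol | CC1=C(C#C/C(C)=C/CO)C(C)(C)C[C@H](O[Si](C)(C)C(C)(C)C)C1
F2 | step 7 | (E)-5-[(R)-4-(tert-butyldimethylsilyloxy)-2,6,6-trimethylcyclohex-1-en-1-yl]-3-methylpent-2-en-4-ynal | CC1=C(C#C/C(C)=C/C=O)C(C)(C)C[C@H](O[Si](C)(C)C(C)(C)C)C1
F3 | step 7 | (2E,4E)-7-[(R)-4-(tert-butyldimethylsilyloxy)-2,6,6-trimethylcyclohex-1-en-1-yl]-5-methylhepta-2,4-dien-6-ynal | CC1=C(C#C/C(C)=C/C=C/C=O)C(C)(C)C[C@H](O[Si](C)(C)C(C)(C)C)C1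
F4 | step 7 | (2E,4E,6E)-9-[(R)-4-(tert-butyldimethylsilyloxy)-2,6,6-trimethylcyclohex-1-en-1-yl]-7-methylnona-2,4,6-trien-8-ynal | CC1=C(C#C/C(C)=C/C=C/C=C/C=O)C(C)(C)C[C@H](O[Si](C)(C)C(C)(C)C)C1
F5 | step 10 | tert-butyl{[(R)-4-[(3E,5E,7E,9E)-3,10-dimethyldodeca-3,5,7,9-tetraene-1,11-diyn-1-yl]-3,5,5-trimethylcyclohex-3-en-1-yl]oxy}dimethylsilane | CC1=C(C#C/C(C)=C/C=C/C=C/C=C(C)/C#C)C(C)(C)C[C@H](O[Si](C)(C)C(C)(C)C)C1
F6 | step 10 | ethyl (2E,6E,8E,10E,12E)-2-bromo-15-[(R)-4-(tert-butyldimethylsilyloxy)-2,6,6-trimethylcyclohex-1-en-1-yl]-6,13-dimethylpentadeca-2,6,8,10,12-pentaene-4,14-diynoate (alkynyl group cis to the ester) | CC1=C(C#C/C(C)=C/C=C/C=C/C=C(C)/C#C/C=C(Br)\C(=O)OCC)C(C)(C)C[C@H](O[Si](C)(C)C(C)(C)C)C1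
F7 | step 10 | (2E,6E,8E,10E,12E)-2-bromo-15-[(R)-4-(tert-butyldimethylsilyloxy)-2,6,6-trimethylcyclohex-1-en-1-yl]-6,13-dimethylpentadeca-2,6,8,10,12-pentaene-4,14-diynoic acid | CC1=C(C#C/C(C)=C/C=C/C=C/C=C(C)/C#C/C=C(Br)\C(=O)O)C(C)(C)C[C@H](O[Si](C)(C)C(C)(C)C)C1
F8 | step 18 | tributyl{(E)-2-[(1S,4S,6R)-4-(tert-butyldimethylsilyloxy)-2,2,6-trimethyl-7-oxabicyclo[4.1.0]heptan-1-yl]ethenyl}stannane | CCCC[Sn](CCCC)(CCCC)/C=C/[C@@]12O[C@]1(C)C[C@@H](O[Si](C)(C)C(C)(C)C)CC2(C)C
F9 | step 19 | 3-{(E)-2-[(1S,4S,6R)-4-(tert-butyldimethylsilyloxy)-2,2,6-trimethyl-7-oxabicyclo[4.1.0]heptan-1-yl]ethenyl}furan-2(5H)-one | O=C1OCC=C1/C=C/[C@@]23O[C@]2(C)C[C@@H](O[Si](C)(C)C(C)(C)C)CC3(C)C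
F10 | step 19 | 3-{(E)-2-[(1S,4S,6R)-4-(tert-butyldimethylsilyloxy)-2,2,6-trimethyl-7-oxabicyclo[4.1.0]heptan-1-yl]ethenyl}-5-[(2E,4E,6E,8E)-11-[(R)-4-(tert-butyldimethylsilyloxy)-2,6,6-trimethylcyclohex-1-en-1-yl]-1-hydroxy-2,9-dimethylundeca-2,4,6,8-tetraen-10-yn-1-yl]furan-2(5H)-one, mixture of isomers at the two new centres | CC1=C(C#C/C(C)=C/C=C/C=C/C=C(C)/C(O)C2C=C(/C=C/[C@@]34O[C@]3(C)C[C@@H](O[Si](C)(C)C(C)(C)C)CC4(C)C)C(=O)O2)C(C)(C)C[C@H](O[Si](C)(C)C(C)(C)C)C1
F11 | step 19 | (Z)-3-{(E)-2-[(1S,4S,6R)-4-(tert-butyldimethylsilyloxy)-2,2,6-trimethyl-7-oxabicyclo[4.1.0]heptan-1-yl]ethenyl}-5-[(2E,4E,6E,8E)-11-[(R)-4-(tert-butyldimethylsilyloxy)-2,6,6-trimethylcyclohex-1-en-1-yl]-2,9-dimethylundeca-2,4,6,8-tetraen-10-yn-1-ylidene]furan-2(5H)-one | CC1=C(C#C/C(C)=C/C=C/C=C/C=C(C)/C=C2C=C(/C=C/[C@@]34O[C@]3(C)C[C@@H](O[Si](C)(C)C(C)(C)C)CC4(C)C)C(=O)O/2)C(C)(C)C[C@H](O[Si](C)(C)C(C)(C)C)C1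
A1 | alternative 1 | (R)-3,5,5-trimethyl-4-[(triisopropylsilyl)ethynyl]cyclohex-3-en-1-yl acetate | CC1=C(C#C[Si](C(C)C)(C(C)C)C(C)C)C(C)(C)C[C@H](OC(C)=O)C1
A2 | alternative 1 | (S,E)-2,6-dimethyl-9-(triisopropylsilyl)nona-1,6-dien-8-yn-4-yl acetate | CC(=C)C[C@H](OC(C)=O)C/C(C)=C/C#C[Si](C(C)C)(C(C)C)C(C)C
A3 | alternative 2 | (Z)-3-{(E)-2-[(1S,4S,6R)-4-(tert-butyldimethylsilyloxy)-2,2,6-trimethyl-7-oxabicyclo[4.1.0]heptan-1-yl]ethenyl}-5-[(E)-2-methyl-4-(triethylsilyloxy)but-2-en-1-ylidene]furan-2(5H)-one | CC[Si](CC)(CC)OC/C=C(C)/C=C1C=C(/C=C/[C@@]23O[C@]2(C)C[C@@H](O[Si](C)(C)C(C)(C)C)CC3(C)C)C(=O)O/1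
A4 | alternative 2 | (1E,3Z,7E)-1-[(1S,4S,6R)-4-(tert-butyldimethylsilyloxy)-2,2,6-trimethyl-7-oxabicyclo[4.1.0]heptan-1-yl]-3-iodo-7-methyl-9-(triethylsilyloxy)nona-1,3,7-trien-5-one | CC[Si](CC)(CC)OC/C=C(C)/CC(=O)/C=C(\I)/C=C/[C@@]12O[C@]1(C)C[C@@H](O[Si](C)(C)C(C)(C)C)CC2(C)C
A5 | alternative 3 | [(1R,4S,6R)-4-(tert-butyldimethylsilyloxy)-2,2,6-trimethyl-7-oxabicyclo[4.1.0]heptan-1-yl]methanol | OC[C@@]12O[C@]1(C)C[C@@H](O[Si](C)(C)C(C)(C)C)CC2(C)C
A6 | alternative 3 | [(R)-4-(tert-butyldimethylsilyloxy)-2,6,6-trimethylcyclohex-1-en-1-yl]methanol | CC1=C(CO)C(C)(C)C[C@H](O[Si](C)(C)C(C)(C)C)C1
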